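## Retrosynthetic overview
1. Niveusin B comes from a macrocyclic 3-oxo/10-hydroxy enone by removing silyl groups. The C3 hemiketal forms transannularly, and the C3 configuration is forced by the bicyclic bridge. The enone comes from the C3 allylic alcohol by MnO2 oxidation.
2. The 10-membered ring and its cis C4=C5 alkene come from a macro-ring-closing metathesis (RCM) of a C6-vinyl lactone with a 2-(silyloxymethyl)allyl carbinol. The carbinol comes from an NHK addition of 2-bromoallyl TBS ether to a C3 aldehyde, which is unmasked by cleaving the prenyl alkene of (S)-linalool. Linalool supplies C10 with its configuration, plus C1–C4, C8–C10, C14 and C15.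
3. The trans-lactone and C7/C8 come from SmI2 ketyl–butenolide coupling of the linalool-derived C8 aldehyde with (R)-5-vinylbutenolide. The angelate and the α-methylene group are added afterwards.
4. Rings form in this order: lactone (Step 7), then 10-membered carbocycle (Step 14), then THF hemiketal (Step 16).

Assumptions: (a) the target is the closed bicyclic hemiketal as drawn; (b) the SmI2 coupling gives the (8R) diastereomer as the major or at least a separable product.

## Route

**Step 1**
Reactants: 1 (S)-(+)-linalool
Product: 2 (S)-linalool triethylsilyl ether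
Conditions: TESOTf, 2,6-lutidine, CH2Cl2, –78 → 0 °C
Reagents that add atoms: TESOTf, CC[Si](CC)(CC)OS(=O)(=O)C(F)(F)F
Why: Silylation masks the tertiary alcohol, which otherwise would give a β-hydroxy aldehyde in Step 3; the C10 stereocenter is untouched.

**Step 2**
Reactants: 2
Product: 3 (S)-3,7-dimethyl-3-(triethylsilyloxy)oct-6-en-1-ol
Conditions: 9-BBN, THF, 0 °C → rt; then NaOH, H2O2
Reagents that add atoms: hydrogen peroxide, OO (supplies the OH oxygen)
Why: 9-BBN hydroborates the monosubstituted vinyl group anti-Markovnikov, with complete selectivity over the trisubstituted prenyl alkene; C10 is not involved.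

**Step 3**
Reactants: 3
Product: 4 (S)-3,7-dimethyl-3-(triethylsilyloxy)oct-6-enal (C8 aldehyde)
Conditions: TEMPO (cat.), PhI(OAc)2, CH2Cl2, rt
Reagents that add atoms: none
Why: TEMPO/BAIB oxidation of a primary alcohol to the aldehyde under mild conditions that leave the alkene and the silyl ether intact; the aldehyde is used immediately.

**Step 4**
Reactants: 5 acrolein; 6 ethyl propiolate
Product: 7 (R)-ethyl 4-hydroxyhex-5-en-2-ynoate
Conditions: Et2Zn, (S,S)-ProPhenol (10 mol%), Ph3P=O, toluene, 4 °C
Reagents that add atoms: none beyond the two reactants (the ethyl groups of Et2Zn are lost)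
Why: Zn-ProPhenol catalysed asymmetric alkynylation of an aldehyde sets C6; the ligand enantiomer is chosen to give the (R)-carbinol.

**Step 5**
Reactants: 7
Product: 8 (R)-5-vinylfuran-2(5H)-one
Conditions: H2 (1 atm), Lindlar catalyst, quinoline, EtOAc, rt; then TsOH (cat.), CH2Cl2
Reagents that add atoms: hydrogen, [H][H]
Why: Lindlar semi-hydrogenation gives the Z-enoate, which lactonises under acid without touching the carbinol stereocenter (acid avoids γ-deprotonation and racemisation).

**Step 6**
Reactants: 9 2-bromoallyl alcohol
Product: 10 2-bromoallyl TBS ether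
Conditions: TBSCl, imidazole, DMF, rt
Reagents that add atoms: TBSCl, C[Si](C)(C(C)(C)C)Cl
Why: Standard silylation to make the NHK partner; it also carries C15.

**Step 7**
Reactants: 4 aldehyde; 8 (R)-5-vinylbutenolide (2 equiv)
Product: 11 trans-lactone carrying the C8 carbinol (C7 and C8 new)
Conditions: SmI2, HMPA, t-BuOH, THF, –78 °C
Reagents that add atoms: none (t-BuOH only supplies H)
Why: Proposed new method: the Sm(III) ketyl of an aliphatic aldehyde adds to the β-carbon (C7) of the 5-vinylbutenolide and the Sm enolate is protonated; the closest known reaction is the Fukuzawa SmI2 aldehyde–enoate coupling. C7 is set trans to the C6 vinyl by attack on the less hindered face, and C8 is set by a Sm-chelated arrangement, with the (8R) isomer assumed to be major and any (8S) isomer separated.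

**Step 8**
Reactants: 11
Product: 12 C8 angelate
Conditions: angelic acid, 2,4,6-Cl3C6H2COCl, Et3N, THF, 0 °C; then 11, DMAP, toluene, rt (Yamaguchi)
Reagents that add atoms: angelic acid, OC(=O)/C(C)=C\C
Why: Yamaguchi esterification at the C8 alcohol retains the Z-alkene of the angelate, and C8 is not epimerised.

**Step 9**
Reactants: 12
Product: 13 α-(dimethylaminomethyl) lactone (C11 epimers)
Conditions: LiHMDS, THF, –78 °C; then Me2N=CH2+ I–, –78 → 0 °C
Reagents that add atoms: Eschenmoser's salt, C=[N+](C)C.[I-]
Why: Lactone enolate Mannich aminomethylation; the C11 stereocenter is destroyed in the next step, and C7–H is not acidic, so C6/C7 are retained.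

**Step 10**
Reactants: 13
Product: 14 α-methylene-γ-lactone
Conditions: MeI, CH2Cl2, rt; then aq. NaHCO3
Reagents that add atoms: none (MeI only quaternises the amine; NMe3 is expelled)
Why: Quaternisation followed by E1cB-type elimination forms the exocyclic methylene; a mild base avoids isomerisation to the endocyclic alkene.

**Step 11**
Reactants: 14
Product: 15 6,7-epoxide of the prenyl group (epimeric mixture)
Conditions: mCPBA (1.0 equiv), NaHCO3, CH2Cl2, –20 °C
Reagents that add atoms: mCPBA, OOC(=O)c1cccc(Cl)c1 (adds O)
Why: The electron-rich trisubstituted alkene reacts much faster than the vinyl group or the electron-poor acrylate and angelate alkenes; the new epoxide stereocenters are destroyed in Step 12.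

**Step 12**
Reactants: 15
Product: 16 C3 aldehyde (loses acetone)
Conditions: H5IO6, Et2O/THF, 0 °C → rt
Reagents that add atoms: none (periodate is the oxidant)
Why: Epoxide hydrolysis and periodate glycol cleavage give the aldehyde and acetone. If the tertiary TES ether is lost, the γ-hydroxy aldehyde closes to a lactol that still reacts in Step 13.

**Step 13**
Reactants: 16; 10
Product: 17 C3 allylic alcohol with the 2-(TBSOCH2)allyl unit (C3 epimers, about 1:1)
Conditions: CrCl2, NiCl2 (cat.), DMF, rt
Reagents that add atoms: none beyond 10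
Why: The Nozaki–Hiyama–Kishi vinylchromium addition is chemoselective for the aldehyde and forms C3–C4; the C3 configuration is irrelevant because C3 is oxidised in Step 15.

**Step 14**
Reactants: 17
Product: 18 macrocyclic (Z)-C4=C5 alkene, C3 alcohol, C10-OTES, C15-OTBS
Conditions: Hoveyda–Grubbs II (20 mol%), 1,4-benzoquinone (cat.), toluene (1 mM), 80 °C
Reagents that add atoms: none (ethylene is lost)
Why: Proposed new method: the Ru alkylidene formed on the C6 vinyl group closes onto the hindered 1,1-disubstituted C4=CH2 to give a trisubstituted alkene in a 10-membered ring; the closest known reaction is medium-ring RCM onto 2-substituted allyl carbinols. The trans-fused lactone pre-organises the chain, the cis (Z) alkene is the less strained geometry in a 10-membered ring, and the α-methylene and angelate alkenes are unreactive.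

**Step 15**
Reactants: 18
Product: 19 macrocyclic C3 enone
Conditions: activated MnO2, CH2Cl2, rt
Reagents that add atoms: none
Why: MnO2 oxidises only the free allylic alcohol (C15 is silylated and C8 is acylated), and both C3 epimers converge to one enone.

**Step 16**
Reactants: 19
Product: 20 niveusin B
Conditions: HF·pyridine, pyridine, THF, 0 °C → rt
Reagents that add atoms: none
Why: HF·pyridine removes the C10-TES and C15-TBS groups, and the freed tertiary C10-OH adds to the C3 ketone to give the bridged hemiketal; the bridging six-atom chain allows only one C3 configuration, the cis-bridged (3R) hemiketal, fixed by the C10 configuration.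

## Compound list

| No. | Name | SMILES | Role |
|---|---|---|---|
| 1 | (S)-(+)-linalool | C=C[C@@](C)(O)CCC=C(C)C | starting material |
| 2 | (S)-linalool TES ether | C=C[C@@](C)(O[Si](CC)(CC)CC)CCC=C(C)C | intermediate |
| 3 | (S)-3,7-dimethyl-3-(TESO)oct-6-en-1-ol | OCC[C@](C)(CCC=C(C)C)O[Si](CC)(CC)CC | intermediate |
| 4 | (S)-3,7-dimethyl-3-(TESO)oct-6-enal | O=CC[C@](C)(CCC=C(C)C)O[Si](CC)(CC)CC | intermediate |
| 5 | acrolein | C=CC=O | starting material |
| 6 | ethyl propiolate | C#CC(=O)OCC | starting material |
| 7 | (R)-ethyl 4-hydroxyhex-5-en-2-ynoate | CCOC(=O)C#C[C@H](O)C=C | intermediate |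
| 8 | (R)-5-vinylfuran-2(5H)-one | C=C[C@H]1OC(=O)C=C1 | intermediate |
| 9 | 2-bromoallyl alcohol | C=C(Br)CO | starting material |
| 10 | 2-bromoallyl TBS ether | C=C(Br)CO[Si](C)(C)C(C)(C)C | intermediate |
| 11 | trans-lactone with C8 alcohol | C=C[C@H]1OC(=O)C[C@@H]1[C@H](O)C[C@](C)(CCC=C(C)C)O[Si](CC)(CC)CC | intermediate |
| 12 | C8 angelate of 11 | C=C[C@H]1OC(=O)C[C@@H]1[C@H](OC(=O)/C(C)=C\C)C[C@](C)(CCC=C(C)C)O[Si](CC)(CC)CC | intermediate |
| 13 | α-(dimethylaminomethyl) lactone | C=C[C@H]1OC(=O)C(CN(C)C)[C@@H]1[C@H](OC(=O)/C(C)=C\C)C[C@](C)(CCC=C(C)C)O[Si](CC)(CC)CC | intermediate |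
| 14 | α-methylene lactone | C=C[C@H]1OC(=O)C(=C)[C@@H]1[C@H](OC(=O)/C(C)=C\C)C[C@](C)(CCC=C(C)C)O[Si](CC)(CC)CC | intermediate |
| 15 | prenyl epoxide | C=C[C@H]1OC(=O)C(=C)[C@@H]1[C@H](OC(=O)/C(C)=C\C)C[C@](C)(CCC2OC2(C)C)O[Si](CC)(CC)CC | intermediate |
| 16 | C3 aldehyde | C=C[C@H]1OC(=O)C(=C)[C@@H]1[C@H](OC(=O)/C(C)=C\C)C[C@](C)(CCC=O)O[Si](CC)(CC)CC | intermediate |
| 17 | NHK adduct (C3 epimers) | C=C[C@H]1OC(=O)C(=C)[C@@H]1[C@H](OC(=O)/C(C)=C\C)C[C@](C)(CCC(O)C(=C)CO[Si](C)(C)C(C)(C)C)O[Si](CC)(CC)CC | intermediate |
| 18 | macrocyclic Z-alkene | C=C1C(=O)O[C@@H]2/C=C(/CO[Si](C)(C)C(C)(C)C)C(O)CC[C@](C)(O[Si](CC)(CC)CC)C[C@@H](OC(=O)/C(C)=C\C)[C@@H]12 | intermediate |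
| 19 | macrocyclic enone | C=C1C(=O)O[C@@H]2/C=C(/CO[Si](C)(C)C(C)(C)C)C(=O)CC[C@](C)(O[Si](CC)(CC)CC)C[C@@H](OC(=O)/C(C)=C\C)[C@@H]12 | intermediate |
| 20 | niveusin B | C=C1C(=O)O[C@@H]2/C=C(/CO)[C@@]3(O)CC[C@@](C)(C[C@@H](OC(=O)/C(C)=C\C)[C@@H]12)O3 | target |

## Totals
Total steps: 16. Longest linear sequence: 13 (Steps 1, 2, 3, 7, 8, 9, 10, 11, 12, 13, 14, 15, 16).

## Three steps most likely to fail
1. **Step 14 (macro-RCM).** The risks are a hindered 1,1-disubstituted partner, oligomerisation, and formation of the E-alkene. Fallback: change the ring closure to an intramolecular NHK of a Z-vinyl iodide onto a C3 aldehyde. The vinyl iodide comes from Red-Al/I2 on a 2-butyne-1,4-diol-derived propargylic alcohol and has the correct Z geometry by design. A second option is to photoisomerise an E-enone so that the Z-isomer is trapped as the hemiketal.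
2. **Step 7 (SmI2 coupling).** The risks are C8 diastereoselectivity, aldehyde pinacol coupling, and translactonisation to the 8,12-olide. Fallback: conjugate addition of the 2-lithio-1,3-dithiane of aldehyde 4 to butenolide 8, then dithiane removal and reagent-controlled (CBS or Noyori) reduction of the C8 ketone.
3. **Step 13 (NHK in the presence of the α-methylene lactone).** Cr(II)/Ni can reduce or add to the acrylate. Fallback: move the α-methylenation (Steps 9–10) after the RCM, so that Steps 13–14 run on the saturated lactone with C3 protected as a TES ether.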